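## Retrosynthetic overview
1. Target ← vinyl-dioxane **13** by oxidative cleavage of the vinyl group to the methyl ester (the last step).
2. **13** ← tertiary silyl peroxide/secondary mesylate **12** by 6-exo SN2 closure of the 1,2-dioxane ring, with inversion at C3.
3. **12** ← mesylate **11** by the key radical step: Co/O2/silane Markovnikov peroxidation of the trisubstituted olefin, which forms the C6–O bond at the quaternary centre.
4. **11** ← anti-homoallylic alcohol **10** (E-crotylboration sets C2′ and C3) ← β,γ-unsaturated aldehyde **9** ← cross-metathesis of enone-olefin **6** with butenol.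
5. The cyclohexenone ring is formed first (Michael/Dieckmann, then Stork–Danheiser); the dioxane ring is formed last.

Assumptions:
- Vinylogous-ester formation occurs at the less hindered carbonyl of dione **3**.
- The C5=C6 E/Z ratio is irrelevant, because C6 becomes a planar radical.
- C6 cannot be controlled in the radical step, so the two C6 epimers are separated after ring closure.

## Route

**Step 1**
Reactants: **1** methyl isobutyrate; **2** ethyl vinyl ketone
Product: **3** 2,4,4-trimethylcyclohexane-1,3-dione
Conditions: KOt-Bu, THF/t-BuOH, 0 °C → reflux
Reagents that add atoms: none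
Why: The tertiary ester enolate adds 1,4 to the vinyl ketone, and the resulting ketone enolate closes onto the ester (Dieckmann) with loss of MeOH. This is a tandem Michael–Dieckmann reaction, analogous to the 4,4-dimethylcyclohexane-1,3-dione preparation, and it sets the gem-dimethyl and 2-methyl pattern.

**Step 2**
Reactants: **3**
Product: **4** 3-isobutoxy-2,6,6-trimethylcyclohex-2-en-1-one
Conditions: i-BuOH, cat. TsOH, PhMe, Dean–Stark reflux
Reagents that add atoms: isobutanol, CC(C)CO
Why: Acid-catalysed vinylogous esterification occurs at the carbonyl remote from the quaternary carbon. This leaves the hindered ketone next to CMe2 free for the next step.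

**Step 3**
Reactants: **4**; **5** 4-bromo-2-methylbut-1-ene
Product: **6** 2,4,4-trimethyl-3-(3-methylbut-3-en-1-yl)cyclohex-2-en-1-one
Conditions: (i) **5**, Mg, THF → RMgBr; CeCl3, THF, −78 → 0 °C, add **4**; (ii) 2 M HCl, THF, 25 °C
Reagents that add atoms: none (the Grignard reagent is made from **5**)
Why: Organocerium 1,2-addition to the ketone, which has no enolisable α-H, followed by acid-mediated transposition (Stork–Danheiser) puts the chain on the carbon next to CMe2 and moves the carbonyl to the remote position. This gives the 3-alkyl-2,4,4-trimethylcyclohexenone directly.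

**Step 4**
Reactants: **6**; **7** but-3-en-1-ol
Product: **8** 4-methyl-6-(2,6,6-trimethyl-3-oxocyclohex-1-en-1-yl)hex-3-en-1-ol (E/Z mixture)
Conditions: Hoveyda–Grubbs II (5 mol%), **7** (5 equiv), CH2Cl2, 45 °C
Reagents that add atoms: none (ethylene is lost)
Why: Cross-metathesis of the 1,1-disubstituted olefin with a terminal olefin gives the trisubstituted olefin that the radical step needs. The tetrasubstituted enone is inert, and the E/Z ratio does not matter.

**Step 5**
Reactants: **8**
Product: **9** 4-methyl-6-(2,6,6-trimethyl-3-oxocyclohex-1-en-1-yl)hex-3-enal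
Conditions: Dess–Martin periodinane, NaHCO3, CH2Cl2, 0 °C; use crude immediately
Reagents that add atoms: none
Why: Buffered Dess–Martin oxidation of the primary alcohol gives the aldehyde, and the buffer and low temperature limit isomerisation of the β,γ-olefin into conjugation.

**Step 6**
Reactants: **9**
Product: **10** 3-[(6R,7S)-6-hydroxy-3,7-dimethylnona-3,8-dien-1-yl]-2,4,4-trimethylcyclohex-2-en-1-one
Conditions: (E)-crotyl-B(Ipc)2 (from (E)-2-butene, KOt-Bu/n-BuLi, then Ipc2BOMe, BF3·OEt2), THF, −78 °C; then NaOH, H2O2
Reagents that add atoms: (E)-crotyl unit, C/C=C/C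
Why: Brown crotylboration proceeds through a chair Zimmerman–Traxler transition state. The E-crotyl geometry gives the anti relationship between Me and OH, and the Ipc enantiomer (chosen to give the (R)-carbinol) fixes the absolute configuration at C2′ and C3. The anti alcohol is required because step 9 inverts C3, and the vinyl group is a non-acidic masked ester, so no E1cB elimination can occur later.

**Step 7**
Reactants: **10**
Product: **11** the (6R,7S)-mesylate of **10**
Conditions: MsCl, Et3N, CH2Cl2, 0 °C
Reagents that add atoms: MsCl, CS(=O)(=O)Cl
Why: Mesylation of the secondary alcohol proceeds with retention and installs the leaving group before any peroxide is present.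

**Step 8 (key radical step)**
Reactants: **11**
Product: **12** the tertiary triethylsilyl peroxide of **11**, as a C6 epimeric mixture (about 1:1)
Conditions: Co(acac)2 (10 mol%), Et3SiH (2 equiv), O2 (1 atm), 1,2-DCE, 25 °C
Reagents that add atoms: Et3SiH, CC[SiH](CC)CC; O2, O=O
Why: This is the Isayama–Mukaiyama peroxidation. Co–H transfers H• to C5 of the trisubstituted olefin and gives the tertiary C6 radical, which is trapped by O2 at diffusion-controlled rate. The resulting peroxyl species is reduced and silylated, giving the hindered tertiary C–O bond. The more substituted olefin reacts much faster than the monosubstituted vinyl group, and the enone and mesylate are inert. C6 is formed as a mixture of epimers because the radical is planar and remote from C3.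

**Step 9**
Reactants: **12**
Product: **13** 3-(2-{(3S,6R)-3-[(2S)-but-3-en-2-yl]-6-methyl-1,2-dioxan-6-yl}ethyl)-2,4,4-trimethylcyclohex-2-en-1-one; the 6-epimer is removed here
Conditions: TBAF (3 equiv), THF/DMF 1:1, 0 → 25 °C; then HPLC or silica separation of the C6 epimers
Reagents that add atoms: none
Why: Fluoride releases the tertiary peroxy anion, which displaces the secondary mesylate by 6-exo-tet SN2 (intramolecular peroxide alkylation). Inversion converts C3 (R) to C3 (S). Both C6 epimers close, and the (3S,6R) epimer, which has the C3 side chain and C6 chain diequatorial in the chair, should predominate slightly. It is separated from its 6-epimer.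

**Step 10**
Reactants: **13**
Product: **14** methyl (2R)-2-[(3S,6R)-6-methyl-6-[2-(2,6,6-trimethyl-3-oxocyclohex-1-en-1-yl)ethyl]-1,2-dioxan-3-yl]propanoate (methyl diacarnoate A)
Conditions: O3 (1 equiv), CH2Cl2/MeOH 3:1, −78 °C; then Ac2O, Et3N, DMAP, 0 → 25 °C
Reagents that add atoms: MeOH, CO; O3, [O-][O+]=O
Why: Ozonolysis in methanol gives an α-methoxy hydroperoxide, which Ac2O/Et3N dehydrates to the methyl ester (Schreiber protocol). The electron-poor tetrasubstituted enone and the dialkyl peroxide survive at −78 °C, and C2′ keeps its configuration (S → R only by the CIP priority change from vinyl to CO2Me).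

## Compound list
1 | methyl isobutyrate | COC(=O)C(C)C | starting material
2 | ethyl vinyl ketone | C=CC(=O)CC | starting material
3 | 2,4,4-trimethylcyclohexane-1,3-dione | CC1C(=O)CCC(C)(C)C1=O | intermediate
4 | 3-isobutoxy-2,6,6-trimethylcyclohex-2-en-1-one | CC(C)COC1=C(C)C(=O)C(C)(C)CC1 | intermediate
5 | 4-bromo-2-methylbut-1-ene | C=C(C)CCBr | starting material
6 | 2,4,4-trimethyl-3-(3-methylbut-3-en-1-yl)cyclohex-2-en-1-one | C=C(C)CCC1=C(C)C(=O)CCC1(C)C | intermediate
7 | but-3-en-1-ol | C=CCCO | starting material
8 | 4-methyl-6-(2,6,6-trimethyl-3-oxocyclohex-1-en-1-yl)hex-3-en-1-ol | OCCC=C(C)CCC1=C(C)C(=O)CCC1(C)C | intermediate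
9 | 4-methyl-6-(2,6,6-trimethyl-3-oxocyclohex-1-en-1-yl)hex-3-enal | O=CCC=C(C)CCC1=C(C)C(=O)CCC1(C)C | intermediate
10 | anti-homoallylic alcohol (6R,7S) | C=C[C@H](C)[C@H](O)CC=C(C)CCC1=C(C)C(=O)CCC1(C)C | intermediate
11 | (6R,7S)-mesylate | C=C[C@H](C)[C@H](OS(C)(=O)=O)CC=C(C)CCC1=C(C)C(=O)CCC1(C)C | intermediate
12 | tertiary triethylsilyl peroxide (C6 epimeric mixture) | C=C[C@H](C)[C@H](OS(C)(=O)=O)CCC(C)(OO[Si](CC)(CC)CC)CCC1=C(C)C(=O)CCC1(C)C | intermediate
13 | vinyl 1,2-dioxane (3S,6R) | C=C[C@H](C)[C@@H]1CC[C@@](C)(CCC2=C(C)C(=O)CCC2(C)C)OO1 | intermediate
14 | methyl diacarnoate A | COC(=O)[C@H](C)[C@@H]1CC[C@@](C)(CCC2=C(C)C(=O)CCC2(C)C)OO1 | target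

## Totals
- Total steps: 10.
- Longest linear sequence: 10 (**1** → **14**); **5** and **7** join as small starting materials at steps 3 and 4.

## Three steps most likely to fail
1. **Step 9, peroxide SN2 closure.** The hindered tertiary peroxide anion attacking a β-branched secondary mesylate may lose to E2 elimination, and the C6 dr may be poor.
   Fallback (changes the approach): make the (E)-enoate by Wittig on **9** with Ph3P=C(Me)CO2Me instead of crotylating, run the step 8 peroxidation, and close by base-mediated peroxy-Michael addition (DBU). Then separate the diastereomers by HPLC.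
2. **Step 8, chemoselective peroxidation.** The monosubstituted vinyl group or the enone may compete, and the silyl peroxide may over-reduce to the tertiary alcohol.
   Fallback (ionic instead of radical O2 trapping): Mukaiyama hydration (Co(acac)2/PhSiH3/O2, i-PrOH) to the tertiary alcohol, then SN1 hydroperoxidation with H2O2 and catalytic acid in HFIP. Close as in step 9.
3. **Step 4, cross-metathesis of the hindered 1,1-disubstituted olefin.** Yields may be low, with homodimerisation of butenol.
   Fallback (no metathesis): ozonolyse **6** to the methyl ketone, then Wittig with the ylide from (3-hydroxypropyl)triphenylphosphonium bromide to give **8**.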